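**Retrosynthetic overview** (natural-product numbering: C1 = alkyne CH, C15 = methyl, ring oxygen between C7 and C12)

1. The acetate, the Z-enyne (Peterson olefination of a C4 aldehyde) and the C13 bromide (SN2 inversion of the 13R alcohol) are installed after the ring is made.
2. The oxepene is opened at C10–C11. C10 is an sp2 carbon of the cis ring alkene C9=C10 and C11 is the ring CH2 next to the ether carbon C12, so the ring (O, C7, C8, C9, C10, C11, C12) unfolds to a Z-bromoalkene and a primary β-alkoxy iodide held together only by the C7–O–C12 ether, with no stereocentre at a reacting carbon.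
3. The acyclic ether comes from O-alkylation of the C7 alcohol with bromoacetic acid, an Evans syn glycolate aldol with propanal (sets C12 and C13), reductive removal of the auxiliary (C11 alcohol) and iodination.
4. The C7 alcohol comes from chelation-controlled propargylation of the aldehyde derived from (S)-butane-1,2,4-triol (C4–C7, C6 from the chiral pool), then alkyne to Z-bromoalkene.
5. Ring order: the temporary 1,3-dioxane (4-methoxybenzylidene acetal over O4 and O6) is formed in step 1, the oxepene in step 11, and the dioxane is opened again in step 13.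

Key step: step 11

Remark: the SMILES is read as (6S,7S,12R,13S) with a cis-2,7-disubstituted oxepene; Dx stands for the (2S,4S)-2-(4-methoxyphenyl)-1,3-dioxan-4-yl group and PMB for 4-methoxybenzyl; compounds 5 and 23 are taken as purchasable.

**Route**

Step 1
Reactants: 1 (S)-butane-1,2,4-triol; 2 4-methoxybenzaldehyde dimethyl acetal
Product: 3 [(2S,4S)-2-(4-methoxyphenyl)-1,3-dioxan-4-yl]methanol
Conditions: camphorsulfonic acid (cat.), CH2Cl2, 25 °C
Reagents that add atoms: none
Why: Acid-catalysed transacetalisation under thermodynamic control should give the six-membered 2,4-O-arylidene acetal with the aryl group equatorial and cis to the C4 substituent (acetal carbon 2S by equilibration, carbinol carbon from the chiral pool), leaving the primary hydroxyl free.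

Step 2
Reactants: 3 [(2S,4S)-2-(4-methoxyphenyl)-1,3-dioxan-4-yl]methanol
Product: 4 (2S,4S)-2-(4-methoxyphenyl)-1,3-dioxane-4-carbaldehyde
Conditions: Dess–Martin periodinane, pyridine, CH2Cl2, 0 to 25 °C
Reagents that add atoms: none
Why: Dess–Martin oxidation under buffered conditions should give the α-alkoxy aldehyde without epimerisation or acetal cleavage, and it is used crude.

Step 3
Reactants: 4 (2S,4S)-2-(4-methoxyphenyl)-1,3-dioxane-4-carbaldehyde; 5 allenyltributylstannane
Product: 6 (1S)-1-Dx-but-3-yn-1-ol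
Conditions: MgBr2·OEt2, CH2Cl2, −78 to −20 °C
Reagents that add atoms: none
Why: Chelation-controlled SE2' propargylation: magnesium bridges the aldehyde oxygen and ring O3 (Cram chelate), the allenylstannane attacks the face away from ring C5, and the new carbinol C7 should form syn to the C6 oxygen, i.e. S.

Step 4
Reactants: 6 (1S)-1-Dx-but-3-yn-1-ol
Product: 7 (1S)-4-bromo-1-Dx-but-3-yn-1-ol
Conditions: N-bromosuccinimide, AgNO3 (10 mol %), acetone, 25 °C, dark
Reagents that add atoms: N-bromosuccinimide, O=C1CCC(=O)N1Br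
Why: Silver-catalysed electrophilic bromination of the terminal alkyne (via the silver acetylide) should give the 1-bromoalkyne without touching the hydroxyl or the acetal.

Step 5
Reactants: 7 (1S)-4-bromo-1-Dx-but-3-yn-1-ol
Product: 8 (1S,3Z)-4-bromo-1-Dx-but-3-en-1-ol
Conditions: 2-nitrobenzenesulfonylhydrazide, Et3N, THF/i-PrOH, 25 °C
Reagents that add atoms: none
Why: Diimide reduction transfers H2 syn across the bromoalkyne in a concerted six-centre step, which should give the Z-1-bromoalkene without hydrogenolysis of the C–Br bond.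

Step 6
Reactants: 8 (1S,3Z)-4-bromo-1-Dx-but-3-en-1-ol; 9 bromoacetic acid
Product: 10 2-{[(1S,3Z)-4-bromo-1-Dx-but-3-en-1-yl]oxy}acetic acid
Conditions: NaH (3.5 equiv), THF, 0 to 25 °C; NaH2PO4 work-up at 0 °C
Reagents that add atoms: none
Why: Williamson etherification of the sodium alkoxide with sodium bromoacetate occurs at oxygen only, so C7 keeps its configuration, and the low temperature should spare the Z-bromoalkene from anti-elimination.

Step 7
Reactants: 10 2-{[(1S,3Z)-4-bromo-1-Dx-but-3-en-1-yl]oxy}acetic acid; 11 (S)-4-benzyloxazolidin-2-one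
Product: 13 (S)-4-benzyl-3-(2-{[(1S,3Z)-4-bromo-1-Dx-but-3-en-1-yl]oxy}acetyl)oxazolidin-2-one, via pivalic mixed anhydride 12 (not isolated)
Conditions: pivaloyl chloride, Et3N, THF, −78 to 0 °C; then 11/n-BuLi (THF, −78 °C), −78 to 0 °C
Reagents that add atoms: pivaloyl chloride, CC(C)(C)C(=O)Cl (its atoms remain only in intermediate 12)
Why: N-Acylation of the lithiated oxazolidinone by the mixed anhydride should occur at the less hindered glycolyl carbonyl and gives the imide needed for the auxiliary-controlled aldol.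

Step 8
Reactants: 13 (S)-4-benzyl-3-(2-{[(1S,3Z)-4-bromo-1-Dx-but-3-en-1-yl]oxy}acetyl)oxazolidin-2-one; 14 propanal
Product: 16 (S)-4-benzyl-3-[(2S,3R)-2-{[(1S,3Z)-4-bromo-1-Dx-but-3-en-1-yl]oxy}-3-hydroxypentanoyl]oxazolidin-2-one, via dibutylboron Z-enolate 15 (not isolated)
Conditions: Bu2BOTf, Et3N, CH2Cl2, −78 to 0 °C; propanal, −78 to 0 °C; pH 7 buffer, MeOH, H2O2, 0 °C
Reagents that add atoms: dibutylboron trifluoromethanesulfonate, CCCCB(CCCC)OS(=O)(=O)C(F)(F)F (its atoms remain only in intermediate 15)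
Why: Evans syn aldol reaction: the Z-boron enolate reacts with propanal through a Zimmerman–Traxler chair on the face opposite the benzyl group of the auxiliary, which should set C12 (2S in the imide) and C13 (3R) with the ether oxygen and the new hydroxyl syn.

Step 9
Reactants: 16 (S)-4-benzyl-3-[(2S,3R)-2-{[(1S,3Z)-4-bromo-1-Dx-but-3-en-1-yl]oxy}-3-hydroxypentanoyl]oxazolidin-2-one
Product: 17 (2R,3R)-2-{[(1S,3Z)-4-bromo-1-Dx-but-3-en-1-yl]oxy}pentane-1,3-diol
Conditions: LiBH4, MeOH (2 equiv), THF, 0 °C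
Reagents that add atoms: none
Why: Reductive cleavage of the N-acyl oxazolidinone with LiBH4 should give the primary C11 alcohol and return the auxiliary, leaving the bromoalkene, the acetal and both new stereocentres untouched.

Step 10
Reactants: 17 (2R,3R)-2-{[(1S,3Z)-4-bromo-1-Dx-but-3-en-1-yl]oxy}pentane-1,3-diol
Product: 18 (2S,3R)-2-{[(1S,3Z)-4-bromo-1-Dx-but-3-en-1-yl]oxy}-1-iodopentan-3-ol
Conditions: I2, PPh3, imidazole, CH2Cl2, 0 °C
Reagents that add atoms: iodine, II
Why: Appel-type iodination should be selective for the primary hydroxyl over the hindered secondary one and creates no stereocentre (the descriptor at C12 changes only through the priority of iodine).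

Step 11
Reactants: 18 (2S,3R)-2-{[(1S,3Z)-4-bromo-1-Dx-but-3-en-1-yl]oxy}-1-iodopentan-3-ol
Product: 19 (1R)-1-[(2R,7S)-7-Dx-2,3,6,7-tetrahydrooxepin-2-yl]propan-1-ol
Conditions: NiBr2(MeOCH2CH2OMe) (20 mol %), 4,4'-di-tert-butyl-2,2'-bipyridine (20 mol %), Mn powder (3 equiv), NaI (0.5 equiv), N,N-dimethylacetamide, 25 °C, 18 added by syringe pump over 10 h to 0.005 M
Reagents that add atoms: none
Why: Proposed new method: zerovalent nickel bearing the bipyridine ligand should insert into the alkenyl C10–Br bond with retention of the Z geometry, monovalent nickel formed under Mn reduction should abstract iodine from the primary C11–I bond, the C11 radical should be captured by the alkenylnickel centre of the same chain to give an eight-membered trivalent nickelacycle, and reductive elimination should form C10–C11. The closest known reaction type is the intermolecular nickel-catalysed reductive cross-electrophile coupling of alkenyl bromides with primary alkyl iodides, which keeps the alkene geometry and tolerates free hydroxyl groups and acetals; its use to close a medium-ring ether is the extension proposed here. The oxepene is closed by C(sp2)–C(sp3) reductive elimination from the nickelacycle (ring contraction from eight to seven atoms), not by addition to a π bond, so the alkene stays at C9=C10 and no exo or endo question arises in the productive path. No stereocentre is formed: C7, C12 and C13 are not reacting carbons and a β-alkoxy radical at C11 does not fragment, so the configurations from steps 3 and 8 are carried through and the cis ring alkene is the Z-bromoalkene of step 5. The step needs chemoselectivity between the two carbon–halogen bonds, which the pairing of sp2 C–Br (oxidative addition) with sp3 C–I (halogen abstraction) should secure, and ring closure in preference to oligomerisation, 6-exo attack of the C11 radical on C9 or a 1,5-hydrogen shift from C8, which the cis alkene and the C7–O–C12 ether (chain ends five atoms apart), slow addition at high dilution and the high nickel loading are expected to secure.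

Step 12
Reactants: 19 (1R)-1-[(2R,7S)-7-Dx-2,3,6,7-tetrahydrooxepin-2-yl]propan-1-ol
Product: 20 (2S,4S)-4-[(2S,7R)-7-[(1S)-1-bromopropyl]-2,3,6,7-tetrahydrooxepin-2-yl]-2-(4-methoxyphenyl)-1,3-dioxane
Conditions: CBr4, P(n-C8H17)3, toluene, 70 °C
Reagents that add atoms: carbon tetrabromide, BrC(Br)(Br)Br
Why: Appel bromination proceeds through the alkoxyphosphonium ion and SN2 displacement by bromide, which should invert C13 from R to S.

Step 13
Reactants: 20 (2S,4S)-4-[(2S,7R)-7-[(1S)-1-bromopropyl]-2,3,6,7-tetrahydrooxepin-2-yl]-2-(4-methoxyphenyl)-1,3-dioxane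
Product: 21 (3S)-3-[(2S,7R)-7-[(1S)-1-bromopropyl]-2,3,6,7-tetrahydrooxepin-2-yl]-3-(PMB-oxy)propan-1-ol
Conditions: i-Bu2AlH, CH2Cl2, −78 to 0 °C; Rochelle salt work-up
Reagents that add atoms: none
Why: Regioselective reductive opening of the arylidene acetal: aluminium coordinates the less hindered primary oxygen, so the PMB ether should end on the secondary C6 oxygen and the primary C4 hydroxyl is released.

Step 14
Reactants: 21 (3S)-3-[(2S,7R)-7-[(1S)-1-bromopropyl]-2,3,6,7-tetrahydrooxepin-2-yl]-3-(PMB-oxy)propan-1-ol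
Product: 22 (3S)-3-[(2S,7R)-7-[(1S)-1-bromopropyl]-2,3,6,7-tetrahydrooxepin-2-yl]-3-(PMB-oxy)propanal
Conditions: Dess–Martin periodinane, pyridine, CH2Cl2, 0 to 25 °C
Reagents that add atoms: none
Why: Dess–Martin oxidation under buffered conditions should give the β-alkoxy aldehyde without β-elimination.

Step 15
Reactants: 22 (3S)-3-[(2S,7R)-7-[(1S)-1-bromopropyl]-2,3,6,7-tetrahydrooxepin-2-yl]-3-(PMB-oxy)propanal; 23 1,3-bis(triisopropylsilyl)propyne
Product: 24 (2S,7R)-7-[(1S)-1-bromopropyl]-2-[(1S,3Z)-1-(PMB-oxy)-6-(triisopropylsilyl)hex-3-en-5-yn-1-yl]-2,3,6,7-tetrahydrooxepine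
Conditions: 23, n-BuLi, THF, −78 °C; then 22, −78 to −20 °C
Reagents that add atoms: none
Why: Peterson olefination with the lithiated bis-silylpropyne: the bulky silyl groups favour the adduct that undergoes syn-elimination of silanolate to the Z-enyne, and the hindered, weakly basic anion should spare the secondary bromide at low temperature.

Step 16
Reactants: 24 (2S,7R)-7-[(1S)-1-bromopropyl]-2-[(1S,3Z)-1-(PMB-oxy)-6-(triisopropylsilyl)hex-3-en-5-yn-1-yl]-2,3,6,7-tetrahydrooxepine
Product: 25 (2S,7R)-7-[(1S)-1-bromopropyl]-2-[(1S,3Z)-1-(PMB-oxy)hex-3-en-5-yn-1-yl]-2,3,6,7-tetrahydrooxepine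
Conditions: Bu4NF, THF, 0 °C
Reagents that add atoms: none
Why: Fluoride-induced desilylation of the alkynylsilane should free the terminal alkyne while the secondary bromide and the PMB ether survive at 0 °C.

Step 17
Reactants: 25 (2S,7R)-7-[(1S)-1-bromopropyl]-2-[(1S,3Z)-1-(PMB-oxy)hex-3-en-5-yn-1-yl]-2,3,6,7-tetrahydrooxepine
Product: 26 (1S,3Z)-1-[(2S,7R)-7-[(1S)-1-bromopropyl]-2,3,6,7-tetrahydrooxepin-2-yl]hex-3-en-5-yn-1-ol
Conditions: 2,3-dichloro-5,6-dicyano-1,4-benzoquinone, CH2Cl2/pH 7 buffer, 0 °C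
Reagents that add atoms: none
Why: Oxidative cleavage of the PMB ether (benzylic hydride abstraction, hydrolysis of the oxocarbenium ion) should free the C6 hydroxyl without touching the enyne, the ring alkene or the bromide.

Step 18
Reactants: 26 (1S,3Z)-1-[(2S,7R)-7-[(1S)-1-bromopropyl]-2,3,6,7-tetrahydrooxepin-2-yl]hex-3-en-5-yn-1-ol
Product: 27 (1S,3Z)-1-[(2S,7R)-7-[(1S)-1-bromopropyl]-2,3,6,7-tetrahydrooxepin-2-yl]hex-3-en-5-yn-1-yl acetate
Conditions: Ac2O, pyridine, 4-(dimethylamino)pyridine (cat.), CH2Cl2, 0 to 25 °C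
Reagents that add atoms: acetic anhydride, CC(=O)OC(C)=O
Why: Nucleophile-catalysed acetylation of the secondary alcohol should give the acetate with retention at C6.

**Compound list**

1 | (S)-butane-1,2,4-triol | OCC[C@H](O)CO | starting material
2 | 4-methoxybenzaldehyde dimethyl acetal | COc1ccc(cc1)C(OC)OC | starting material
3 | [(2S,4S)-2-(4-methoxyphenyl)-1,3-dioxan-4-yl]methanol | OC[C@@H]1CCO[C@H](c2ccc(OC)cc2)O1 | intermediate
4 | (2S,4S)-2-(4-methoxyphenyl)-1,3-dioxane-4-carbaldehyde | O=C[C@@H]1CCO[C@H](c2ccc(OC)cc2)O1 | intermediate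
5 | allenyltributylstannane (tributyl(propa-1,2-dienyl)stannane) | C=C=C[Sn](CCCC)(CCCC)CCCC | starting material
6 | (1S)-1-[(2S,4S)-2-(4-methoxyphenyl)-1,3-dioxan-4-yl]but-3-yn-1-ol | C#CC[C@H](O)[C@@H]1CCO[C@H](c2ccc(OC)cc2)O1 | intermediate
7 | (1S)-4-bromo-1-[(2S,4S)-2-(4-methoxyphenyl)-1,3-dioxan-4-yl]but-3-yn-1-ol | BrC#CC[C@H](O)[C@@H]1CCO[C@H](c2ccc(OC)cc2)O1 | intermediate
8 | (1S,3Z)-4-bromo-1-[(2S,4S)-2-(4-methoxyphenyl)-1,3-dioxan-4-yl]but-3-en-1-ol | Br/C=C\C[C@H](O)[C@@H]1CCO[C@H](c2ccc(OC)cc2)O1 | intermediate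
9 | bromoacetic acid | OC(=O)CBr | starting material
10 | 2-{[(1S,3Z)-4-bromo-1-[(2S,4S)-2-(4-methoxyphenyl)-1,3-dioxan-4-yl]but-3-en-1-yl]oxy}acetic acid | Br/C=C\C[C@H](OCC(O)=O)[C@@H]1CCO[C@H](c2ccc(OC)cc2)O1 | intermediate
11 | (S)-4-benzyloxazolidin-2-one | O=C1N[C@@H](Cc2ccccc2)CO1 | starting material
12 | mixed anhydride of 10 with pivalic acid | Br/C=C\C[C@H](OCC(=O)OC(=O)C(C)(C)C)[C@@H]1CCO[C@H](c2ccc(OC)cc2)O1 | intermediate (not isolated)
13 | (S)-4-benzyl-3-(2-{[(1S,3Z)-4-bromo-1-[(2S,4S)-2-(4-methoxyphenyl)-1,3-dioxan-4-yl]but-3-en-1-yl]oxy}acetyl)oxazolidin-2-one | Br/C=C\C[C@H](OCC(=O)N1[C@@H](Cc2ccccc2)COC1=O)[C@@H]3CCO[C@H](c4ccc(OC)cc4)O3 | intermediate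
14 | propanal | CCC=O | starting material
15 | dibutylboron Z-enolate of 13 | Br/C=C\C[C@H](O/C=C(\OB(CCCC)CCCC)N1[C@@H](Cc2ccccc2)COC1=O)[C@@H]3CCO[C@H](c4ccc(OC)cc4)O3 | intermediate (not isolated)
16 | (S)-4-benzyl-3-[(2S,3R)-2-{[(1S,3Z)-4-bromo-1-[(2S,4S)-2-(4-methoxyphenyl)-1,3-dioxan-4-yl]but-3-en-1-yl]oxy}-3-hydroxypentanoyl]oxazolidin-2-one | Br/C=C\C[C@H](O[C@@H]([C@H](O)CC)C(=O)N1[C@@H](Cc2ccccc2)COC1=O)[C@@H]3CCO[C@H](c4ccc(OC)cc4)O3 | intermediate
17 | (2R,3R)-2-{[(1S,3Z)-4-bromo-1-[(2S,4S)-2-(4-methoxyphenyl)-1,3-dioxan-4-yl]but-3-en-1-yl]oxy}pentane-1,3-diol | Br/C=C\C[C@H](O[C@@H]([C@H](O)CC)CO)[C@@H]1CCO[C@H](c2ccc(OC)cc2)O1 | intermediate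
18 | (2S,3R)-2-{[(1S,3Z)-4-bromo-1-[(2S,4S)-2-(4-methoxyphenyl)-1,3-dioxan-4-yl]but-3-en-1-yl]oxy}-1-iodopentan-3-ol | Br/C=C\C[C@H](O[C@@H]([C@H](O)CC)CI)[C@@H]1CCO[C@H](c2ccc(OC)cc2)O1 | intermediate
19 | (1R)-1-[(2R,7S)-7-[(2S,4S)-2-(4-methoxyphenyl)-1,3-dioxan-4-yl]-2,3,6,7-tetrahydrooxepin-2-yl]propan-1-ol | COc1ccc(cc1)[C@H]2OCC[C@H](O2)[C@@H]3CC=CC[C@H]([C@H](O)CC)O3 | intermediate
20 | (2S,4S)-4-[(2S,7R)-7-[(1S)-1-bromopropyl]-2,3,6,7-tetrahydrooxepin-2-yl]-2-(4-methoxyphenyl)-1,3-dioxane | COc1ccc(cc1)[C@H]2OCC[C@H](O2)[C@@H]3CC=CC[C@H]([C@@H](Br)CC)O3 | intermediate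
21 | (3S)-3-[(2S,7R)-7-[(1S)-1-bromopropyl]-2,3,6,7-tetrahydrooxepin-2-yl]-3-[(4-methoxybenzyl)oxy]propan-1-ol | OCC[C@H](OCc1ccc(OC)cc1)[C@@H]2CC=CC[C@H]([C@@H](Br)CC)O2 | intermediate
22 | (3S)-3-[(2S,7R)-7-[(1S)-1-bromopropyl]-2,3,6,7-tetrahydrooxepin-2-yl]-3-[(4-methoxybenzyl)oxy]propanal | O=CC[C@H](OCc1ccc(OC)cc1)[C@@H]2CC=CC[C@H]([C@@H](Br)CC)O2 | intermediate
23 | 1,3-bis(triisopropylsilyl)propyne | CC(C)[Si](C(C)C)(C(C)C)CC#C[Si](C(C)C)(C(C)C)C(C)C | starting material
24 | (2S,7R)-7-[(1S)-1-bromopropyl]-2-[(1S,3Z)-1-[(4-methoxybenzyl)oxy]-6-(triisopropylsilyl)hex-3-en-5-yn-1-yl]-2,3,6,7-tetrahydrooxepine | CC(C)[Si](C(C)C)(C(C)C)C#C/C=C\C[C@H](OCc1ccc(OC)cc1)[C@@H]2CC=CC[C@H]([C@@H](Br)CC)O2 | intermediate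
25 | (2S,7R)-7-[(1S)-1-bromopropyl]-2-[(1S,3Z)-1-[(4-methoxybenzyl)oxy]hex-3-en-5-yn-1-yl]-2,3,6,7-tetrahydrooxepine | C#C/C=C\C[C@H](OCc1ccc(OC)cc1)[C@@H]2CC=CC[C@H]([C@@H](Br)CC)O2 | intermediate
26 | (1S,3Z)-1-[(2S,7R)-7-[(1S)-1-bromopropyl]-2,3,6,7-tetrahydrooxepin-2-yl]hex-3-en-5-yn-1-ol | C#C/C=C\C[C@H](O)[C@@H]1CC=CC[C@H]([C@@H](Br)CC)O1 | intermediate
27 | (1S,3Z)-1-[(2S,7R)-7-[(1S)-1-bromopropyl]-2,3,6,7-tetrahydrooxepin-2-yl]hex-3-en-5-yn-1-yl acetate | C#C/C=C\C[C@H](OC(C)=O)[C@@H]1CC=CC[C@H]([C@@H](Br)CC)O1 | target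

**Step count and risks**

Total step count: 18. Longest linear sequence: 18 steps (from 1 to 27).

Steps most likely to fail:

1. Step 11 (proposed new method). The C11 radical may escape capture by nickel on its own chain, leading to intermolecular coupling and oligomers, 6-exo addition to C9, a 1,5-hydrogen shift from the allylic C8 or simple reduction of the C–I bond. The fallback uses known two-electron chemistry and sets out from 18: copper-catalysed borylation (CuI, PPh3, LiOMe, bis(pinacolato)diboron, DMF, 25 °C) should give the pinacol boronate F1, KHF2 in MeOH/H2O should convert it into the potassium trifluoroborate F2, and an intramolecular B-alkyl Suzuki–Miyaura coupling with the Z-bromoalkene (PdCl2[1,1'-bis(diphenylphosphino)ferrocene], Cs2CO3, toluene/H2O, 80 °C, 0.005 M) should close the same C10–C11 bond with retention of alkene geometry and come back to the route at 19.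

2. Step 12. The ring oxygen may participate in the ionising alkoxyphosphonium intermediate (oxonium formation, hence retention or ring contraction), and E2 elimination may compete at 70 °C. The fallback sets out from 19: chloromethanesulfonyl chloride and 2,6-lutidine (CH2Cl2, 0 °C) should give the chloromethanesulfonate F3, which is displaced with inversion by LiBr in THF at 25 to 50 °C, an isolated sulfonate with an external nucleophile at lower temperature, and it comes back at 20.

3. Step 15. Z selectivity may erode in the silanolate elimination, and the basic reagent may cause β-elimination of the C6 ether from the aldehyde. The fallback sets out from 22: Stork–Zhao iodo-olefination (Ph3P=CHI from (iodomethyl)triphenylphosphonium iodide and NaN(SiMe3)2, THF/HMPA, −78 °C) should give the Z-iodoalkene F4, Sonogashira coupling with trimethylsilylacetylene (Pd(PPh3)4, CuI, i-Pr2NH, 25 °C) the trimethylsilyl enyne F5, and K2CO3 in MeOH at 0 °C removes the silyl group to come back at 25.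

Further compounds
F1 | step 11 | (2R,3R)-2-{[(1S,3Z)-4-bromo-1-[(2S,4S)-2-(4-methoxyphenyl)-1,3-dioxan-4-yl]but-3-en-1-yl]oxy}-1-(4,4,5,5-tetramethyl-1,3,2-dioxaborolan-2-yl)pentan-3-ol | Br/C=C\C[C@H](O[C@@H]([C@H](O)CC)CB1OC(C)(C)C(C)(C)O1)[C@@H]2CCO[C@H](c3ccc(OC)cc3)O2
F2 | step 11 | potassium [(2R,3R)-2-{[(1S,3Z)-4-bromo-1-[(2S,4S)-2-(4-methoxyphenyl)-1,3-dioxan-4-yl]but-3-en-1-yl]oxy}-3-hydroxypentyl]trifluoroborate | Br/C=C\C[C@H](O[C@@H]([C@H](O)CC)C[B-](F)(F)F)[C@@H]1CCO[C@H](c2ccc(OC)cc2)O1.[K+]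
F3 | step 12 | (1R)-1-[(2R,7S)-7-[(2S,4S)-2-(4-methoxyphenyl)-1,3-dioxan-4-yl]-2,3,6,7-tetrahydrooxepin-2-yl]propyl chloromethanesulfonate | COc1ccc(cc1)[C@H]2OCC[C@H](O2)[C@@H]3CC=CC[C@H]([C@H](OS(=O)(=O)CCl)CC)O3
F4 | step 15 | (2S,7R)-7-[(1S)-1-bromopropyl]-2-[(1S,3Z)-4-iodo-1-[(4-methoxybenzyl)oxy]but-3-en-1-yl]-2,3,6,7-tetrahydrooxepine | I/C=C\C[C@H](OCc1ccc(OC)cc1)[C@@H]2CC=CC[C@H]([C@@H](Br)CC)O2
F5 | step 15 | (2S,7R)-7-[(1S)-1-bromopropyl]-2-[(1S,3Z)-1-[(4-methoxybenzyl)oxy]-6-(trimethylsilyl)hex-3-en-5-yn-1-yl]-2,3,6,7-tetrahydrooxepine | C[Si](C)(C)C#C/C=C\C[C@H](OCc1ccc(OC)cc1)[C@@H]2CC=CC[C@H]([C@@H](Br)CC)O2
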